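**Retrosynthetic overview**
- Feature: in ring A of the lower (epiafzelechin) unit, the pyran oxygen O1 on C8a and the bond from C8 to upper C4 are ortho neighbours, with the C7 oxygen next to C8. This is the addition pattern of the 3-alkoxyaryne C8≡C8a: nucleophile at C8a, carbon electrophile at C8.
- Last disconnection: hydrogenation of the upper C3=C4 bond (sets upper C4) together with removal of six benzyl ethers.
- Key disconnection: lower O1–C8a and lower C8–upper C4, both formed in one flask from the open-chain bromoarene alcohol 16 and the flavenyl triflate 21.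
- 16 comes from an Evans syn glycolate aldol (sets lower C2 and C3, O3 benzylated, O on C2 free) and a copper-catalysed aryl Grignard–alkyl triflate coupling (C4–C4a). 21 comes from an asymmetric aryl conjugate addition to a chromone (sets upper C2).
- Ring order: the upper pyran ring comes with the chromone; the lower pyran ring is closed in the key step; no ring is formed afterwards.

Key step: step 13

Remark: flavan numbering is used; "upper" is the 4',7-dioxygenated flavan unit and "lower" the epiafzelechin unit. The lower O1 enters the ring on C2 without the C2–O bond being broken, so the open chain must be syn-(1R,2R) from the start; the syn aldol delivers exactly this and no benzylic inversion is needed.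

**Route**

Step 1
Reactants: 1 5-bromoresorcinol
Product: 2 1,3-bis(benzyloxy)-5-bromobenzene
Conditions: BnBr (2.2 equiv), K2CO3, DMF, 60 °C
Reagents that add atoms: benzyl bromide, BrCc1ccccc1
Why: Williamson ether synthesis: both phenoxides are benzylated by SN2 on benzyl bromide and the aryl bromide is untouched.

Step 2
Reactants: 2 1,3-bis(benzyloxy)-5-bromobenzene
Product: 3 1,5-bis(benzyloxy)-3-bromo-2-iodobenzene
Conditions: N-iodosuccinimide (1.05 equiv), CF3CO2H (cat.), MeCN, 0 → 23 °C
Reagents that add atoms: N-iodosuccinimide, O=C1CCC(=O)N1I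
Why: Electrophilic aromatic iodination of the resorcinol diether should go para to one ether oxygen, at the carbon next to bromine, rather than into the more crowded position between the two benzyloxy groups, which places iodine where the side chain will later sit.

Step 3
Reactants: 4 (S)-4-benzyloxazolidin-2-one; 5 (benzyloxy)acetyl chloride
Product: 7 (S)-4-benzyl-3-[(benzyloxy)acetyl]oxazolidin-2-one, via N-lithio oxazolidinone 6 (not isolated)
Conditions: n-BuLi, THF, −78 °C; then 5, −78 → 0 °C
Reagents that add atoms: none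
Why: N-Acylation of the lithiated Evans oxazolidinone by the acid chloride gives the glycolate imide that carries the future O3 benzyl ether.

Step 4
Reactants: 7 (S)-4-benzyl-3-[(benzyloxy)acetyl]oxazolidin-2-one; 8 4-(benzyloxy)benzaldehyde
Product: 10 (S)-4-benzyl-3-[(2S,3R)-2-(benzyloxy)-3-[4-(benzyloxy)phenyl]-3-hydroxypropanoyl]oxazolidin-2-one, via Z boron enolate 9 (not isolated)
Conditions: Bu2BOTf (1.2 equiv), Et3N (1.4 equiv), CH2Cl2, −78 → 0 °C; 8, −78 → 0 °C; H2O2, MeOH, pH 7 buffer
Reagents that add atoms: none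
Why: Evans syn aldol reaction: the Z boron enolate reacts through a chair Zimmerman–Traxler transition state on the enolate face away from the auxiliary benzyl group, which sets both lower-unit stereocentres at once (propanoyl C2 S and C3 R, the 2,3-syn pair that maps onto 2R,3R of the flavan) and leaves the benzylic oxygen free and the neighbouring one benzylated.

Step 5
Reactants: 10 the syn aldol adduct
Product: 11 (S)-4-benzyl-3-[(2S,3R)-2-(benzyloxy)-3-[4-(benzyloxy)phenyl]-3-[(tert-butyldimethylsilyl)oxy]propanoyl]oxazolidin-2-one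
Conditions: TBSOTf, 2,6-lutidine, CH2Cl2, 0 °C
Reagents that add atoms: tert-butyldimethylsilyl triflate, CC(C)(C)[Si](C)(C)OS(=O)(=O)C(F)(F)F
Why: Silylation of the secondary benzylic alcohol with the silyl triflate blocks retro-aldol cleavage and masks the future O1 until the side chain is complete.

Step 6
Reactants: 11 the silylated imide
Product: 12 (2R,3R)-2-(benzyloxy)-3-[4-(benzyloxy)phenyl]-3-[(tert-butyldimethylsilyl)oxy]propan-1-ol
Conditions: LiBH4, MeOH (1 equiv), THF, 0 °C
Reagents that add atoms: none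
Why: Reductive cleavage of the N-acyloxazolidinone with LiBH4 gives the primary alcohol without touching the α-stereocentre and releases the auxiliary.

Step 7
Reactants: 12 the primary alcohol
Product: 13 (2R,3R)-2-(benzyloxy)-3-[4-(benzyloxy)phenyl]-3-[(tert-butyldimethylsilyl)oxy]propyl trifluoromethanesulfonate
Conditions: Tf2O, 2,6-lutidine, CH2Cl2, −78 °C; cold aqueous work-up, used crude
Reagents that add atoms: triflic anhydride, O=S(=O)(OS(=O)(=O)C(F)(F)F)C(F)(F)F
Why: O-Sulfonylation of the primary alcohol at low temperature gives the alkyl triflate, which is used at once without purification.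

Step 8
Reactants: 3 1,5-bis(benzyloxy)-3-bromo-2-iodobenzene; 13 the primary triflate
Product: 15 tert-butyl{[(1R,2R)-2-(benzyloxy)-3-[2,4-bis(benzyloxy)-6-bromophenyl]-1-[4-(benzyloxy)phenyl]propyl]oxy}dimethylsilane, via arylmagnesium chloride 14 (not isolated)
Conditions: 3, i-PrMgCl·LiCl, THF, −30 °C; then CuI (10 mol %), 13, −30 → 0 °C
Reagents that add atoms: none
Why: Iodine–magnesium exchange is much faster at C–I than at C–Br and the 2-bromoarylmagnesium species is stable at low temperature, so a copper-catalysed Grignard–alkyl triflate coupling (Kochi-type sp2–sp3 substitution) can form C4–C4a at the primary carbon with both stereocentres untouched.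

Step 9
Reactants: 15 the silyl ether
Product: 16 (1R,2R)-2-(benzyloxy)-3-[2,4-bis(benzyloxy)-6-bromophenyl]-1-[4-(benzyloxy)phenyl]propan-1-ol
Conditions: Bu4NF, THF, 0 → 23 °C
Reagents that add atoms: none
Why: Fluoride-induced desilylation frees the benzylic alcohol and leaves benzyl ethers and the aryl bromide intact.

Step 10
Reactants: 17 7-hydroxy-4H-chromen-4-one
Product: 18 7-(benzyloxy)-4H-chromen-4-one
Conditions: BnBr, K2CO3, acetone, reflux
Reagents that add atoms: benzyl bromide, BrCc1ccccc1
Why: Williamson etherification of the chromone phenol.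

Step 11
Reactants: 18 7-(benzyloxy)-4H-chromen-4-one; 19 4-(benzyloxy)phenylboronic acid
Product: 20 (S)-7-(benzyloxy)-2-[4-(benzyloxy)phenyl]chroman-4-one
Conditions: Pd(OCOCF3)2 (5 mol %), (R)-4-tert-butyl-2-(pyridin-2-yl)-4,5-dihydrooxazole (6 mol %), NH4PF6 (30 mol %), H2O (5 equiv), ClCH2CH2Cl, 60 °C
Reagents that add atoms: none
Why: Palladium-catalysed asymmetric conjugate addition of an arylboronic acid to a chromone: the cationic arylpalladium complex of the pyridine–oxazoline ligand adds aryl to C2 and water protonates the palladium enolate, and the (R)-ligand is chosen as the antipode expected to deliver the aryl group to the face that gives the 2S flavanone, which sets the upper C2 stereocentre.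

Step 12
Reactants: 20 the (S)-flavanone
Product: 21 (S)-7-(benzyloxy)-2-[4-(benzyloxy)phenyl]-2H-chromen-4-yl trifluoromethanesulfonate
Conditions: Tf2O, 2,6-di-tert-butyl-4-methylpyridine, CH2Cl2, −78 → 0 °C
Reagents that add atoms: triflic anhydride, O=S(=O)(OS(=O)(=O)C(F)(F)F)C(F)(F)F
Why: Enol triflate formation by O-triflation of the ketone and loss of a C3 proton to the hindered pyridine avoids a free enolate, so the pyranone ring cannot open by β-elimination of the phenoxide and C2 keeps its configuration.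

Step 13
Reactants: 16 the (1R,2R) bromoarene alcohol; 21 the (S)-flavenyl triflate
Product: 26 (2S)-7-(benzyloxy)-2-[4-(benzyloxy)phenyl]-4-[(2R,3R)-3,5,7-tris(benzyloxy)-2-[4-(benzyloxy)phenyl]chroman-8-yl]-2H-chromene, via dilithiated bromoarene 22 (not isolated), via aryne lithium alkoxide 23 (not isolated), via 8-lithioflavan 24 (not isolated), via 8-flavanylzinc chloride 25 (not isolated)
Conditions: lithium 2,2,6,6-tetramethylpiperidide (from the amine and n-BuLi, 2.15 equiv), THF, −78 °C; −78 → −20 °C; ZnCl2 (1.3 equiv), −20 → 23 °C; then 21, Pd2(dba)3 (2.5 mol %), 2-dicyclohexylphosphino-2',6'-diisopropoxybiphenyl (10 mol %), 50 °C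
Reagents that add atoms: none
Why: Proposed new method: the lithium amide first forms the alkoxide and then removes C8–H, the ring proton between bromine and the C7 benzyloxy group; on warming, 22 loses LiBr to give the 3-alkoxyaryne 23 (C8≡C8a), the tethered alkoxide adds to C8a, and the C8 aryllithium 24, flanked by O1 and the C7 ether oxygen and therefore a weaker base than the lithium amide, should persist beside the free amine until ZnCl2 turns it into arylzinc 25, which undergoes Negishi coupling with enol triflate 21. The closest known reactions are base-induced aryne cyclisations of halophenyl alkanols and alkylamines to chromans and indolines with electrophilic trapping of the new aryl anion, and Negishi couplings of 2,6-dialkoxyarylzinc halides with alkenyl triflates; new is their union in one flask with an alkoxide as the nucleophile. The lower pyran ring closes by attack of oxygen on the aryne carbon nearest the chain (C8a), a six-membered closure that is exo with respect to the aryne bond, since C8 stays outside the ring. No stereocentre is formed: the C2–O and C3–O bonds are untouched, so 2R,3R is carried over, and the 2S centre of 21 is not involved. The step needs oxygen at C8a and carbon at C8: the three-atom tether reaches only C8a, the C7 benzyloxy group polarises the aryne in the same sense and stabilises the C8 carbanion, and C6 is never metallated on the productive path, which fixes the 4→8 linkage.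

Step 14
Reactants: 26 the hexabenzylated 4-arylflav-3-ene
Product: 27 (2R,3R)-8-[(2S,4S)-7-hydroxy-2-(4-hydroxyphenyl)chroman-4-yl]-2-(4-hydroxyphenyl)chromane-3,5,7-triol (target)
Conditions: H2 (4 atm), Pd(OH)2/C, THF–MeOH, 23 °C
Reagents that add atoms: none
Why: Heterogeneous catalytic hydrogenation adds H2 syn to the upper C3=C4 bond from the face opposite the C2 aryl group, which places the C4 aryl substituent cis to it (upper C4 S), and the same catalyst removes the six benzyl ethers by hydrogenolysis.

**Compound list**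

1 | 5-bromoresorcinol | Oc1cc(O)cc(Br)c1 | starting material
2 | 1,3-bis(benzyloxy)-5-bromobenzene | Brc1cc(OCc2ccccc2)cc(OCc2ccccc2)c1 | intermediate
3 | 1,5-bis(benzyloxy)-3-bromo-2-iodobenzene | Brc1cc(OCc2ccccc2)cc(OCc2ccccc2)c1I | intermediate
4 | (S)-4-benzyloxazolidin-2-one | O=C1N[C@@H](Cc2ccccc2)CO1 | starting material
5 | (benzyloxy)acetyl chloride | ClC(=O)COCc1ccccc1 | starting material
6 | N-lithio derivative of 4 (formed in the flask) | O=C1OC[C@H](Cc2ccccc2)N1[Li] | intermediate
7 | (S)-4-benzyl-3-[(benzyloxy)acetyl]oxazolidin-2-one | O=C1OC[C@H](Cc2ccccc2)N1C(=O)COCc1ccccc1 | intermediate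
8 | 4-(benzyloxy)benzaldehyde | O=Cc1ccc(OCc2ccccc2)cc1 | starting material
9 | Z dibutylboron enolate of 7 (formed in the flask) | O=C1OC[C@H](Cc2ccccc2)N1/C(OB(CCCC)CCCC)=C/OCc1ccccc1 | intermediate
10 | (S)-4-benzyl-3-[(2S,3R)-2-(benzyloxy)-3-[4-(benzyloxy)phenyl]-3-hydroxypropanoyl]oxazolidin-2-one | O=C1OC[C@H](Cc2ccccc2)N1C(=O)[C@@H](OCc1ccccc1)[C@H](O)c1ccc(OCc2ccccc2)cc1 | intermediate
11 | tert-butyldimethylsilyl ether of 10 | O=C1OC[C@H](Cc2ccccc2)N1C(=O)[C@@H](OCc1ccccc1)[C@H](O[Si](C)(C)C(C)(C)C)c1ccc(OCc2ccccc2)cc1 | intermediate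
12 | (2R,3R)-2-(benzyloxy)-3-[4-(benzyloxy)phenyl]-3-[(tert-butyldimethylsilyl)oxy]propan-1-ol | OC[C@@H](OCc1ccccc1)[C@H](O[Si](C)(C)C(C)(C)C)c1ccc(OCc2ccccc2)cc1 | intermediate
13 | (2R,3R)-2-(benzyloxy)-3-[4-(benzyloxy)phenyl]-3-[(tert-butyldimethylsilyl)oxy]propyl triflate | O=S(=O)(OC[C@@H](OCc1ccccc1)[C@H](O[Si](C)(C)C(C)(C)C)c1ccc(OCc2ccccc2)cc1)C(F)(F)F | intermediate
14 | [2,4-bis(benzyloxy)-6-bromophenyl]magnesium chloride (formed in the flask) | Cl[Mg]c1c(Br)cc(OCc2ccccc2)cc1OCc1ccccc1 | intermediate
15 | tert-butyl{[(1R,2R)-2-(benzyloxy)-3-[2,4-bis(benzyloxy)-6-bromophenyl]-1-[4-(benzyloxy)phenyl]propyl]oxy}dimethylsilane | CC(C)(C)[Si](C)(C)O[C@H](c1ccc(OCc2ccccc2)cc1)[C@H](OCc1ccccc1)Cc1c(OCc2ccccc2)cc(OCc2ccccc2)cc1Br | intermediate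
16 | (1R,2R)-2-(benzyloxy)-3-[2,4-bis(benzyloxy)-6-bromophenyl]-1-[4-(benzyloxy)phenyl]propan-1-ol | O[C@H](c1ccc(OCc2ccccc2)cc1)[C@H](OCc1ccccc1)Cc1c(OCc2ccccc2)cc(OCc2ccccc2)cc1Br | intermediate
17 | 7-hydroxy-4H-chromen-4-one | O=c1ccoc2cc(O)ccc12 | starting material
18 | 7-(benzyloxy)-4H-chromen-4-one | O=c1ccoc2cc(OCc3ccccc3)ccc12 | intermediate
19 | 4-(benzyloxy)phenylboronic acid | OB(O)c1ccc(OCc2ccccc2)cc1 | starting material
20 | (S)-7-(benzyloxy)-2-[4-(benzyloxy)phenyl]chroman-4-one | O=C1C[C@@H](c2ccc(OCc3ccccc3)cc2)Oc2cc(OCc3ccccc3)ccc12 | intermediate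
21 | (S)-7-(benzyloxy)-2-[4-(benzyloxy)phenyl]-2H-chromen-4-yl triflate | O=S(=O)(OC1=C[C@@H](c2ccc(OCc3ccccc3)cc2)Oc2cc(OCc3ccccc3)ccc12)C(F)(F)F | intermediate
22 | lithium alkoxide of 16 lithiated at C8 (formed in the flask) | [Li]O[C@H](c1ccc(OCc2ccccc2)cc1)[C@H](OCc1ccccc1)Cc1c(OCc2ccccc2)cc(OCc2ccccc2)c([Li])c1Br | intermediate
23 | C8–C8a aryne lithium alkoxide (formed in the flask) | [Li]O[C@H](c1ccc(OCc2ccccc2)cc1)[C@H](OCc1ccccc1)CC1=C(OCc2ccccc2)C=C(OCc2ccccc2)C#C1 | intermediate
24 | 8-lithio-tetra-O-benzylepiafzelechin (formed in the flask) | [Li]c1c(OCc2ccccc2)cc(OCc2ccccc2)c2c1O[C@H](c1ccc(OCc3ccccc3)cc1)[C@H](OCc1ccccc1)C2 | intermediate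
25 | (tetra-O-benzylepiafzelechin-8-yl)zinc chloride (formed in the flask) | Cl[Zn]c1c(OCc2ccccc2)cc(OCc2ccccc2)c2c1O[C@H](c1ccc(OCc3ccccc3)cc1)[C@H](OCc1ccccc1)C2 | intermediate
26 | (2S)-7-(benzyloxy)-2-[4-(benzyloxy)phenyl]-4-[(2R,3R)-3,5,7-tris(benzyloxy)-2-[4-(benzyloxy)phenyl]chroman-8-yl]-2H-chromene | C(c1ccccc1)Oc1ccc(cc1)[C@@H]1C=C(c2c(OCc3ccccc3)cc(OCc3ccccc3)c3c2O[C@H](c2ccc(OCc4ccccc4)cc2)[C@H](OCc2ccccc2)C3)c2ccc(OCc3ccccc3)cc2O1 | intermediate
27 | (2R,3R)-8-[(2S,4S)-7-hydroxy-2-(4-hydroxyphenyl)chroman-4-yl]-2-(4-hydroxyphenyl)chromane-3,5,7-triol | Oc1ccc([C@@H]2C[C@H](c3c(O)cc(O)c4c3O[C@H](c3ccc(O)cc3)[C@H](O)C4)c3ccc(O)cc3O2)cc1 | target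

**Totals**

Total step count: 14. Longest linear sequence: 9 steps (steps 3–9, 13, 14).

**Steps most likely to fail**

1. Step 13 (proposed new method).
 - What may go wrong: the C8 carbanion is protonated by the liberated amine, or the metal moves to C6 by proton shuttling. The aryne is captured intermolecularly before the lithium alkoxide closes the ring. Lithiation at C6, benzylic deprotonation of a benzyl ether, or a halogen dance competes. The hindered arylzinc couples slowly.
 - Fallback (known reactions only): setting out from 16, a palladium-catalysed intramolecular C–O coupling (Pd(OAc)2, 2-(di-tert-butylphosphino)-1,1'-binaphthyl, Cs2CO3, toluene, 80 °C) closes the pyran ring without an aryne and should give tetra-O-benzylepiafzelechin F1. NBS in CH2Cl2 at −78 °C should brominate the more accessible C8 to give the 8-bromide F2. Bromine–lithium exchange (n-BuLi, THF, −78 °C) gives 24 with no amine present, ZnCl2 gives 25, and Negishi coupling with 21 under the catalyst of step 13 comes back to the route at 26.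

2. Step 8.
 - What may go wrong: elimination of triflic acid from the β-alkoxy triflate, slow substitution by the doubly ortho-substituted arylcopper species, or loss of magnesium halide from the 2-bromoaryl Grignard on warming.
 - Fallback: setting out from 2, Vilsmeier formylation (POCl3, DMF) next to bromine gives 2,4-bis(benzyloxy)-6-bromobenzaldehyde F3, NaBH4 gives the benzyl alcohol F4, and PBr3 the benzyl bromide F5. The sodium enolate F6 of imide 7 (NaN(SiMe3)2, THF, −78 °C) is alkylated by F5 on the face away from the auxiliary benzyl group to give the alkylated imide F7 (Evans alkylation). LiBH4 gives the alcohol F8 and Dess–Martin periodinane the α-benzyloxy aldehyde F9. Chelation-controlled (Cram chelate) addition of commercial 4-(benzyloxy)phenylmagnesium bromide (MgBr2·OEt2, CH2Cl2, −78 °C) should give the syn alcohol, which is 16, where the route is rejoined.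

3. Step 14.
 - What may go wrong: incomplete saturation or poor facial selectivity at the hindered C3=C4 bond, or hydrogenolysis of a benzylic C2–O1 bond once the phenols are free.
 - Fallback: setting out from 26, ionic hydrogenation (Et3SiH, CF3CO2H, CH2Cl2, −20 °C) protonates C3 and delivers hydride to the C4 benzylic cation on the face away from the C2 aryl group, which should give the hexabenzyl ether of the target F10. Hydrogenolysis of F10 (H2, Pd(OH)2/C) then only removes benzyl groups and comes back to the route at 27.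

**Further compounds**

F1 | step 13 | (2R,3R)-3,5,7-tris(benzyloxy)-2-[4-(benzyloxy)phenyl]chromane (tetra-O-benzylepiafzelechin) | c1c(OCc2ccccc2)cc(OCc2ccccc2)c2c1O[C@H](c1ccc(OCc3ccccc3)cc1)[C@H](OCc1ccccc1)C2
F2 | step 13 | (2R,3R)-3,5,7-tris(benzyloxy)-2-[4-(benzyloxy)phenyl]-8-bromochromane | Brc1c(OCc2ccccc2)cc(OCc2ccccc2)c2c1O[C@H](c1ccc(OCc3ccccc3)cc1)[C@H](OCc1ccccc1)C2
F3 | step 8 | 2,4-bis(benzyloxy)-6-bromobenzaldehyde | O=Cc1c(Br)cc(OCc2ccccc2)cc1OCc1ccccc1
F4 | step 8 | [2,4-bis(benzyloxy)-6-bromophenyl]methanol | OCc1c(Br)cc(OCc2ccccc2)cc1OCc1ccccc1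
F5 | step 8 | 1,5-bis(benzyloxy)-3-bromo-2-(bromomethyl)benzene | BrCc1c(Br)cc(OCc2ccccc2)cc1OCc1ccccc1
F6 | step 8 | sodium Z enolate of 7 | O=C1OC[C@H](Cc2ccccc2)N1/C(O[Na])=C/OCc1ccccc1
F7 | step 8 | (S)-4-benzyl-3-[(R)-2-(benzyloxy)-3-[2,4-bis(benzyloxy)-6-bromophenyl]propanoyl]oxazolidin-2-one | O=C1OC[C@H](Cc2ccccc2)N1C(=O)[C@H](OCc1ccccc1)Cc1c(Br)cc(OCc2ccccc2)cc1OCc1ccccc1
F8 | step 8 | (R)-2-(benzyloxy)-3-[2,4-bis(benzyloxy)-6-bromophenyl]propan-1-ol | OC[C@H](OCc1ccccc1)Cc1c(Br)cc(OCc2ccccc2)cc1OCc1ccccc1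
F9 | step 8 | (R)-2-(benzyloxy)-3-[2,4-bis(benzyloxy)-6-bromophenyl]propanal | O=C[C@H](OCc1ccccc1)Cc1c(Br)cc(OCc2ccccc2)cc1OCc1ccccc1
F10 | step 14 | (2R,3R)-3,5,7-tris(benzyloxy)-2-[4-(benzyloxy)phenyl]-8-[(2S,4S)-7-(benzyloxy)-2-[4-(benzyloxy)phenyl]chroman-4-yl]chromane | C(c1ccccc1)Oc1ccc(cc1)[C@@H]1C[C@H](c2c(OCc3ccccc3)cc(OCc3ccccc3)c3c2O[C@H](c2ccc(OCc4ccccc4)cc2)[C@H](OCc2ccccc2)C3)c2ccc(OCc3ccccc3)cc2O1
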